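**Retrosynthetic overview**
1. Enabling feature: in the oxane ring (O1, C2–C6) the oxygen lies between two fully substituted carbons, the quaternary stereocenter C2 and the gem-dimethyl carbon C6. The triad O1–C2–C3H2 is therefore the retron of a 2,2-disubstituted oxirane (electrophilic CH2 plus latent tertiary alkoxide). C6 is the retron of a tertiary cation from an isopropenyl group.
2. Key disconnection: C3–C4 and O1–C6 are cut together. This is a formal [3+3] annulation of an enantiopure oxirane with the C5 reagent 3-methylbut-3-enylmagnesium bromide (copper-catalysed opening, then acid-triggered 6-exo-trig closure in the same flask).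
3. The oxirane comes from an epoxide relay on (R)-2-methylglycidol. Its ring CH2 is opened by a Grignard reagent cut out of (R)-citronellyl bromide (methine stereocenter and six chain carbons), its CH2OH becomes the new oxirane CH2, and its oxygen ends as the ring oxygen.
4. The chloride terminus carried through the annulation then becomes the nucleophile for the Weinreb amide of (S)-isopropylideneglyceric acid (acetoxy stereocenter). Wittig methylenation, acetonide removal and acetylation finish the target.
5. Ring order: temporary oxirane (step 4), then oxane (step 5). The dioxolane is a bought-in protecting ring that is removed in step 9.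

Key step: step 5

**Step 1**
Reactants: 1 (R)-citronellyl bromide [(6R)-8-bromo-2,6-dimethyloct-2-ene]
Product: 2 (4R)-6-bromo-4-methylhexan-1-ol
Conditions: O3, CH2Cl2–MeOH (4:1), −78 °C; then NaBH4 (excess), −78 → 0 °C
Reagents that add atoms: ozone, [O-][O+]=O
Why: Ozonolysis with reductive NaBH4 work-up cleaves the only C=C bond to the primary alcohol, while the C–Br bond and the methyl-bearing stereocenter, which is taken from the chiral pool, are not involved.

**Step 2**
Reactants: 2 (4R)-6-bromo-4-methylhexan-1-ol
Product: 3 (3R)-1-bromo-6-chloro-3-methylhexane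
Conditions: PPh3, N-chlorosuccinimide, CH2Cl2, 0 °C → rt
Reagents that add atoms: N-chlorosuccinimide, O=C1CCC(=O)N1Cl
Why: Appel-type chlorination replaces the primary hydroxyl group by SN2 on the alkoxyphosphonium ion under neutral conditions, which should leave the bromide end unexchanged and give two termini of clearly different reactivity.

**Step 3**
Reactants: 3 (3R)-1-bromo-6-chloro-3-methylhexane; 4 (R)-2-methylglycidol
Product: 6 (2S,6S)-9-chloro-2,6-dimethylnonane-1,2-diol, via chloroalkylmagnesium bromide 5 (not isolated)
Conditions: 3, Mg turnings, THF, 25–30 °C (gives 5, 1.2 equiv); 4 pre-treated with EtMgBr (1.0 equiv), THF, −30 °C; CuI (10 mol %), −30 → 0 °C; aq. work-up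
Reagents that add atoms: none
Why: Magnesium inserts into the C–Br bond far more readily than into the C–Cl bond, and the CuI-catalysed Grignard opening of the epoxide is an SN2 attack on the unsubstituted oxirane carbon, so the oxygen-bearing quaternary center of 4 (a Sharpless epoxidation product) passes unchanged into the tertiary carbinol of 6.

**Step 4**
Reactants: 6 (2S,6S)-9-chloro-2,6-dimethylnonane-1,2-diol
Product: 8 (2S)-2-[(4S)-7-chloro-4-methylheptyl]-2-methyloxirane, via primary monotosylate 7 (not isolated)
Conditions: TsCl (1.05 equiv), Et3N, DMAP (cat.), CH2Cl2, 0 °C → rt; then MeOH, K2CO3, rt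
Reagents that add atoms: none
Why: Only the primary hydroxyl group is sulfonylated, and the tertiary alkoxide then closes the oxirane by intramolecular Williamson substitution (3-exo-tet) at the CH2 carbon, so no bond to the stereocenter is broken and its configuration is retained.

**Step 5**
Reactants: 8 (2S)-2-[(4S)-7-chloro-4-methylheptyl]-2-methyloxirane; 9 4-bromo-2-methylbut-1-ene
Product: 12 (2S)-2-[(4S)-7-chloro-4-methylheptyl]-2,6,6-trimethyloxane, via 3-methylbut-3-enylmagnesium bromide 10 (not isolated), via tertiary alkenol 11 (not isolated)
Conditions: 9, Mg, Et2O, reflux (gives 10, 1.4 equiv); 8, CuI (10 mol %), Et2O, −30 → 0 °C; then in the same flask CH2Cl2, CF3SO3H (1.6 equiv, i.e. 0.2 equiv beyond all basic magnesium species), −40 °C → rt; aq. NaHCO3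
Reagents that add atoms: none
Why: The organocopper species formed from 10 and CuI attacks the unsubstituted oxirane carbon of 8 in an SN2 opening (ring bond C3–C4) and releases the tertiary magnesium alkoxide; acidification in the same flask gives alkenol 11, whose 1,1-disubstituted alkene is protonated at its CH2 terminus to a tertiary cation that the tertiary hydroxyl group captures (ring bond O1–C6). The closest known reaction types are the copper-catalysed Grignard opening of 2,2-disubstituted epoxides and the Brønsted acid-catalysed Markovnikov cycloisomerisation (hydroalkoxylation) of hydroxy alkenes, as in the closure of 2,6-dimethylheptenols to 2,2,6,6-tetramethyloxane, and the two are simply run back to back as a formal [3+3] annulation. The only ring formed, the oxane, closes in the 6-exo-trig mode, and any alkene that first isomerises to the trisubstituted position reaches the same cation and the same ring (6-endo-trig). No new stereocenter arises, because C6 carries two methyl groups, and the quaternary center C2 keeps the configuration of 8, because neither its C–O bond nor any of its C–C bonds is broken. The step needs attack on the oxirane CH2 only (secured by the fully substituted neighbouring carbon and the soft copper nucleophile), Markovnikov protonation (tertiary against primary cation), and protonation of the alkene ahead of ionisation of the tertiary carbinol or of the product ether (secured by low temperature, a small excess of acid and a prompt basic quench). The primary chloride is inert to both stages and the hydroxyl group, placed for six-ring closure, should outrun magnesium-bound bromide in capturing the cation.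

**Step 6**
Reactants: 13 methyl (4S)-2,2-dimethyl-1,3-dioxolane-4-carboxylate
Product: 14 (4S)-N-methoxy-N,2,2-trimethyl-1,3-dioxolane-4-carboxamide
Conditions: MeNH(OMe)·HCl (1.5 equiv), iPrMgCl (3.0 equiv), THF, −20 → 0 °C
Reagents that add atoms: N,O-dimethylhydroxylamine hydrochloride, CNOC.Cl
Why: Weinreb amide formation by attack of the chloromagnesium amide on the ester at low temperature, conditions under which the α-alkoxy stereocenter from the chiral pool should not epimerise.

**Step 7**
Reactants: 12 (2S)-2-[(4S)-7-chloro-4-methylheptyl]-2,6,6-trimethyloxane; 14 (4S)-N-methoxy-N,2,2-trimethyl-1,3-dioxolane-4-carboxamide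
Product: 16 (5S)-1-[(4S)-2,2-dimethyl-1,3-dioxolan-4-yl]-5-methyl-8-[(2S)-2,6,6-trimethyloxan-2-yl]octan-1-one, via alkylmagnesium chloride 15 (not isolated)
Conditions: 12, Mg turnings (activated with a crystal of I2), THF, reflux (gives 15); then 14, THF, 0 °C; aq. work-up
Reagents that add atoms: none
Why: Weinreb ketone synthesis, in which the Grignard reagent from the primary chloride adds once to 14 to give a chelated tetrahedral intermediate that collapses to the ketone only on work-up, which prevents over-addition and spares the α-alkoxy center, while the di-tertiary ether is inert.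

**Step 8**
Reactants: 16 (5S)-1-[(4S)-2,2-dimethyl-1,3-dioxolan-4-yl]-5-methyl-8-[(2S)-2,6,6-trimethyloxan-2-yl]octan-1-one
Product: 17 (4R)-2,2-dimethyl-4-{(6R)-6-methyl-9-[(2S)-2,6,6-trimethyloxan-2-yl]non-1-en-2-yl}-1,3-dioxolane
Conditions: Ph3PCH3Br, NaN(SiMe3)2, THF, 0 °C; then 16, −78 → 0 °C
Reagents that add atoms: methyltriphenylphosphonium bromide, C[P+](c1ccccc1)(c1ccccc1)c1ccccc1.[Br-]
Why: Wittig methylenation with the non-stabilised, lithium-free ylide at low temperature should be faster than enolisation of the α-alkoxy ketone, so the 1,1-disubstituted alkene forms without loss of the adjacent configuration (the descriptor changes only because the priorities change).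

**Step 9**
Reactants: 17 (4R)-2,2-dimethyl-4-{(6R)-6-methyl-9-[(2S)-2,6,6-trimethyloxan-2-yl]non-1-en-2-yl}-1,3-dioxolane
Product: 18 (2R,7R)-7-methyl-3-methylidene-10-[(2S)-2,6,6-trimethyloxan-2-yl]decane-1,2-diol
Conditions: AcOH–H2O (4:1), 40 °C
Reagents that add atoms: none
Why: Mild acid-catalysed acetal hydrolysis frees the 1,2-diol, and aqueous acetic acid is too weak to protonate the alkene or to ionise the di-tertiary oxane ether or the allylic alcohol.

**Step 10**
Reactants: 18 (2R,7R)-7-methyl-3-methylidene-10-[(2S)-2,6,6-trimethyloxan-2-yl]decane-1,2-diol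
Product: 19 (2R,7R)-7-methyl-3-methylidene-10-[(2S)-2,6,6-trimethyloxan-2-yl]decane-1,2-diyl diacetate (target)
Conditions: Ac2O, pyridine, DMAP (cat.), CH2Cl2, 0 °C → rt
Reagents that add atoms: acetic anhydride, CC(=O)OC(C)=O
Why: DMAP-catalysed acylation esterifies the primary and the secondary allylic hydroxyl group with retention, since only O–H bonds are broken.

**Compound list**
1 | (R)-citronellyl bromide [(6R)-8-bromo-2,6-dimethyloct-2-ene] | CC(C)=CCC[C@@H](C)CCBr | starting material
2 | (4R)-6-bromo-4-methylhexan-1-ol | OCCC[C@@H](C)CCBr | intermediate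
3 | (3R)-1-bromo-6-chloro-3-methylhexane | ClCCC[C@@H](C)CCBr | intermediate
4 | (R)-2-methylglycidol [[(2R)-2-methyloxiran-2-yl]methanol] | OC[C@]1(C)CO1 | starting material
5 | [(3R)-6-chloro-3-methylhexyl]magnesium bromide | ClCCC[C@@H](C)CC[Mg]Br | intermediate
6 | (2S,6S)-9-chloro-2,6-dimethylnonane-1,2-diol | ClCCC[C@@H](C)CCC[C@@](O)(C)CO | intermediate
7 | (2S,6S)-9-chloro-2-hydroxy-2,6-dimethylnonyl 4-methylbenzenesulfonate | ClCCC[C@@H](C)CCC[C@@](O)(C)COS(=O)(=O)c1ccc(C)cc1 | intermediate
8 | (2S)-2-[(4S)-7-chloro-4-methylheptyl]-2-methyloxirane | ClCCC[C@@H](C)CCC[C@@]1(C)CO1 | intermediate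
9 | 4-bromo-2-methylbut-1-ene | C=C(C)CCBr | starting material
10 | 3-methylbut-3-enylmagnesium bromide | C=C(C)CC[Mg]Br | intermediate
11 | (6S,10S)-13-chloro-2,6,10-trimethyltridec-1-en-6-ol | ClCCC[C@@H](C)CCC[C@@](O)(C)CCCC(C)=C | intermediate
12 | (2S)-2-[(4S)-7-chloro-4-methylheptyl]-2,6,6-trimethyloxane | ClCCC[C@@H](C)CCC[C@@]1(C)CCCC(C)(C)O1 | intermediate
13 | methyl (4S)-2,2-dimethyl-1,3-dioxolane-4-carboxylate | COC(=O)[C@@H]1COC(C)(C)O1 | starting material
14 | (4S)-N-methoxy-N,2,2-trimethyl-1,3-dioxolane-4-carboxamide | CON(C)C(=O)[C@@H]1COC(C)(C)O1 | intermediate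
15 | {(4S)-4-methyl-7-[(2S)-2,6,6-trimethyloxan-2-yl]heptyl}magnesium chloride | Cl[Mg]CCC[C@@H](C)CCC[C@@]1(C)CCCC(C)(C)O1 | intermediate
16 | (5S)-1-[(4S)-2,2-dimethyl-1,3-dioxolan-4-yl]-5-methyl-8-[(2S)-2,6,6-trimethyloxan-2-yl]octan-1-one | O=C(CCC[C@@H](C)CCC[C@@]1(C)CCCC(C)(C)O1)[C@@H]2COC(C)(C)O2 | intermediate
17 | (4R)-2,2-dimethyl-4-{(6R)-6-methyl-9-[(2S)-2,6,6-trimethyloxan-2-yl]non-1-en-2-yl}-1,3-dioxolane | C=C(CCC[C@@H](C)CCC[C@@]1(C)CCCC(C)(C)O1)[C@@H]2COC(C)(C)O2 | intermediate
18 | (2R,7R)-7-methyl-3-methylidene-10-[(2S)-2,6,6-trimethyloxan-2-yl]decane-1,2-diol | C=C(CCC[C@@H](C)CCC[C@@]1(C)CCCC(C)(C)O1)[C@H](CO)O | intermediate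
19 | (2R,7R)-7-methyl-3-methylidene-10-[(2S)-2,6,6-trimethyloxan-2-yl]decane-1,2-diyl diacetate | C=C(CCC[C@@H](C)CCC[C@@]1(C)CCCC(C)(C)O1)[C@H](COC(C)=O)OC(C)=O | target

**Step count**
Total step count: 10
Longest linear sequence: 9 (steps 1–5 and 7–10; step 6 is a one-step side branch)

**Steps most likely to fail**

1. Step 5.
 - Risk: the acid stage may run past its kinetic window. Reversible ionisation of the tertiary carbinol or of the product ether at the quaternary center would erode its configuration. Capture of the tertiary cation by bromide, or incomplete closure, would lower conversion.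
 - Fallback (sets out from 8, comes back at 12): the copper-catalysed opening is quenched with neutral water and tertiary alkenol 11 is isolated. Iodoetherification with N-iodosuccinimide (NaHCO3, MeCN, 0 °C; 6-exo attack of the hydroxyl group on the tertiary carbon of the iodonium ion) should give (2S)-2-[(4S)-7-chloro-4-methylheptyl]-6-(iodomethyl)-2,6-dimethyloxane F1 as an inconsequential mixture of epimers at the new center. Radical deiodination (Bu3SnH, AIBN, toluene, 80 °C), toward which the primary chloride is much less reactive, then gives 12. No acid is present at any point, so the quaternary center cannot ionise.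

2. Step 8.
 - Risk: the basic ylide may enolise the α-alkoxy ketone, which would epimerise the dioxolane stereocenter or open the ring by β-elimination. Olefination next to the branched carbon may also be slow.
 - Fallback (sets out from 16, comes back at 17): Peterson olefination. The weakly basic organocerium reagent from Me3SiCH2MgCl and CeCl3 (THF, −78 °C) adds to the ketone to give the β-hydroxysilane (6R)-2-[(4S)-2,2-dimethyl-1,3-dioxolan-4-yl]-6-methyl-1-(trimethylsilyl)-9-[(2S)-2,6,6-trimethyloxan-2-yl]nonan-2-ol F2 (carbinol center as a mixture). Treatment with KH in THF at 0 °C brings about syn elimination to 17.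

3. Step 3.
 - Risk: magnesium insertion may lose its preference for the C–Br bond, Wurtz coupling may consume the reagent, and magnesium bromide may open the unprotected epoxy alcohol to a halohydrin before the copper reagent does.
 - Fallback (sets out from 3, comes back at 8): the chain is joined by enolate chemistry and the oxirane stereocenter is set by a catalyst.
 - The sodium enolate of ethyl acetoacetate (NaH, THF–DMF, 50 °C) is alkylated at the bromide end of 3 to give ethyl (5S)-2-acetyl-8-chloro-5-methyloctanoate F3.
 - Saponification and decarboxylation (dilute aq. NaOH, rt; then dilute H2SO4, 60 °C) give (6S)-9-chloro-6-methylnonan-2-one F4.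
 - Catalytic asymmetric Corey–Chaykovsky epoxidation of this methyl ketone gives 8. It uses dimethyloxosulfonium methylide, LaLi3(binaphthoxide)3 in the enantiomeric form that delivers the (S)-oxirane, and a triarylphosphine oxide additive (THF, molecular sieves, rt).

**Further compounds**
F1 | step 5 | (2S)-2-[(4S)-7-chloro-4-methylheptyl]-6-(iodomethyl)-2,6-dimethyloxane | ClCCC[C@@H](C)CCC[C@@]1(C)CCCC(C)(CI)O1
F2 | step 8 | (6R)-2-[(4S)-2,2-dimethyl-1,3-dioxolan-4-yl]-6-methyl-1-(trimethylsilyl)-9-[(2S)-2,6,6-trimethyloxan-2-yl]nonan-2-ol | C[Si](C)(C)CC(O)(CCC[C@@H](C)CCC[C@@]1(C)CCCC(C)(C)O1)[C@@H]2COC(C)(C)O2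
F3 | step 3 | ethyl (5S)-2-acetyl-8-chloro-5-methyloctanoate | ClCCC[C@@H](C)CCC(C(C)=O)C(=O)OCC
F4 | step 3 | (6S)-9-chloro-6-methylnonan-2-one | ClCCC[C@@H](C)CCCC(C)=O
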